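Capped ends cannot outnumber the one-sided end groups charged, since each capped end takes one of them. So the ratio of 5.00 mM to 0.10 M of first end groups, the cap fraction 5.00%, is the most that can be capped.

| flask | first end groups | second end groups | one-sided end groups | remark | time |
|---|---|---|---|---|---|
| south-west | 0.10 M | 0.59 equiv | 5 mM | run made earlier |  |
| north-east | 0.10 M | 11 equiv | 5 mM | run made earlier |  |
| green | 0.10 M | 1.00 equiv | 5.00 mM |  | 4.0 h |
| teal | 0.10 M | 2.00 equiv | 5.00 mM |  | 4.0 h |
| blue | 0.10 M | 4.00 equiv | 5.00 mM |  | 4.0 h |
| violet | 0.10 M | 8.00 equiv | 5.00 mM |  | 4.0 h |
| ochre | 0.10 M | 15.0 equiv | 5.00 mM |  | 4.0 h |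

| run | time / h | links / % | capped ends / % |
|---|---|---|---|
| south-west | 0.667 | 37.2 | 5.3 |
| south-west | 1.33 | 43.8 | 5.1 |
| south-west | 2.00 | 46.3 | 3.7 |
| south-west | 3.00 | 49.4 | 5.5 |
| north-east | 0.250 | 89.7 | 5.1 |
| north-east | 0.500 | 94.1 | 3.8 |
| north-east | 1.33 | 95.0 | 5.0 |
| north-east | 3.00 | 94.9 | 4.2 |

(readings scatter by 1 percentage point)

- the numbers in the tables scatter with a standard deviation of 1 percentage point
- "hardly changes" means that all values lie within two and a half points (for a concentration: within two and a half percent of the largest)

1. share of links in all that became links or capped ends for green, teal, blue, violet, ochre, in this order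
2. the course of these numbers from the first flask to the last (falls, then rises / falls all the way / hardly changes / rises all the way / rises, then falls)

Do the readings reach that limit? Capped ends average 4.90% in the south-west run and 4.53% in the north-east run, with 1 percentage point of scatter on each reading. I take the limit as reached.

How do you reckon the share of links, the selectivity? From the fraction left, not the fraction made. What has reacted is one minus the first end groups left, and of this the cap fraction of the charge is capped, so the share is one minus the cap fraction divided by what has reacted.

And with nothing left? Then the share is 95.0%, provided the capped ends have reached the cap fraction.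

Where is the weak spot? It is a flask with much left. A south-west reading at 3.00 h has 45.1% left, and there the rule gives 90.9%, too far below 95.0% for "hardly changes". With a third left it gives 92.5%, which is 2.5 points down.

Will green stay above that? Green needs 61.7% links from 1.00 equiv in 4.0 h, and the south-west run made 49.4% from 0.59 equiv in 3.00 h. I expect it to pass, and my reckoning stops at that bound.

The forecast gives numbers: 93.6% rising to 95%, so the course hardly changes, with the one-sided groups “quickly and fully consumed”.

The flasks give 93.4% for green up to 95.7% for ochre, a spread of 2.3 points, and the course hardly changes.

    first end groups + second end groups → links (k = 0.00689 /M/s)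
    first end groups + one-sided end groups → capped ends (k = 0.0967 /M/s)
    2 first end groups → self-condensation product (k = 3.10 × 10⁻⁶ /M/s)
    2 second end groups → homo dimer (k = 0.00191 /M/s)

Green at 4.00 h has 24% of its first end groups left, and the cap fraction 5.00% over what reacted gives a share of 93.4%. Ochre at 4.00 h still holds 14% of its one-sided end groups, which takes the cap fraction down to 4.30% capped ends, and the same rule gives 95.7%.

The runs are calculated on assumed constants; noise was put on by code.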